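**Retrosynthetic overview**

1. Numbering used here: ring A is the enolised cyclohexane-1,3,5-trione ring (C1 ring C=O, C2 hexanoyl-bearing, C3 C–OH, C4 quaternary with methyl and prenyl, C5 C–OH, C6 bridge-bearing); ring B is the aromatic ring.
2. The CH2 bridge between C6 of ring A and ring B is cut last: Mannich aminomethylation of trione 15, then elimination and Michael capture by aryl ketone 18 (from phloroglucinol by Friedel–Crafts acylation and para-selective O-methylation).
3. Ring A is cut at C1–C6 (ring closure, thio-Dieckmann) and at C2–C3 (intermolecular C-acylation); both bonds are made in one flask from acid chloride 8 (C10) and β-keto thioester 13 (C8 acyl part).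
4. Enabling feature: in ring A, C1 is an acyl carbon and C6 the α-carbon of the C5 ketone (a β-triketone, Claisen relationship), and the fully substituted C4 between the C3 and C5 carbonyls leaves C6 as the only enolisable carbon of that ketone, excludes aromatisation and cannot epimerise.
5. C4 is set earlier on an acyclic β-keto ester by auxiliary-controlled prenylation of a valine-derived enamine; ring B is present from the start and ring A is the only ring formed (step 7).

Key step: step 7

Assumption: with the L-valine auxiliary, the toluene/HMPA regime is taken to expose the face of the aza-enolate that leads to the (S) ester (if the opposite sense is found, the D-valine ester is used with no other change); enolised β-triketones are written in the tautomer of the target SMILES.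

**Route**

Step 1
Reactants: 1 tert-butyl 2-methyl-3-oxobutanoate; 2 L-valine tert-butyl ester
Product: 3 tert-butyl (2Z)-3-{[(2S)-1-tert-butoxy-3-methyl-1-oxobutan-2-yl]amino}-2-methylbut-2-enoate
Conditions: BF3·OEt2 (cat.), toluene, reflux, Dean–Stark trap
Reagents that add atoms: none
Why: Acid-catalysed condensation of the amine with the ketone carbonyl and azeotropic removal of water should give the Z-configured β-enamino ester, held by an N–H···O=C hydrogen bond (enamine formation).

Step 2
Reactants: 3 tert-butyl (2Z)-3-{[(2S)-1-tert-butoxy-3-methyl-1-oxobutan-2-yl]amino}-2-methylbut-2-enoate; 4 1-bromo-3-methylbut-2-ene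
Product: 6 tert-butyl (2S)-2-acetyl-2,5-dimethylhex-4-enoate, via ketimine 5 (not isolated)
Conditions: LiN(i-Pr)2, toluene, −78 °C; HMPA, then 4, −78 to −55 °C; then 1 M HCl aq, THF, 0 °C to rt
Reagents that add atoms: water, O
Why: N-Deprotonation gives an aza-enolate chelated by the valine ester carbonyl, whose isopropyl group shields one face, so the allylic bromide should alkylate C2 from the open face (chiral-auxiliary SN2 alkylation of a lithiated β-enamino ester) and set the quaternary (S) centre, after which mild acid hydrolysis of the ketimine frees the ketone and returns the auxiliary.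

Step 3
Reactants: 6 tert-butyl (2S)-2-acetyl-2,5-dimethylhex-4-enoate
Product: 7 (2S)-2-acetyl-2,5-dimethylhex-4-enoic acid
Conditions: CF3CO2H, CH2Cl2, 0 °C; evaporation below 10 °C, used at once
Reagents that add atoms: none
Why: Acidolysis of the tert-butyl ester (loss of 2-methylpropene) should free the acid without touching the quaternary centre, and the short cold exposure limits decarboxylation of the β-keto acid and protonation of the prenyl alkene.

Step 4
Reactants: 7 (2S)-2-acetyl-2,5-dimethylhex-4-enoic acid
Product: 8 (2S)-2-acetyl-2,5-dimethylhex-4-enoyl chloride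
Conditions: 1-chloro-N,N,2-trimethylprop-1-en-1-amine, CH2Cl2, 0 °C; solution used directly
Reagents that add atoms: 1-chloro-N,N,2-trimethylprop-1-en-1-amine, CC(C)=C(Cl)N(C)C
Why: The α-chloroenamine converts the acid into the acid chloride under neutral conditions without free HCl (acid chloride formation), so the prenyl alkene should survive, and the product has no α-hydrogen and cannot form a ketene or epimerise.

Step 5
Reactants: 9 2,2-dimethyl-1,3-dioxane-4,6-dione; 10 hexanoyl chloride
Product: 11 5-(1-hydroxyhexylidene)-2,2-dimethyl-1,3-dioxane-4,6-dione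
Conditions: pyridine, CH2Cl2, 0 °C to rt; 1 M HCl wash
Reagents that add atoms: none
Why: The acidic methylene of the dioxanedione should be C-acylated by the acid chloride in the presence of pyridine (acylation of an active methylene compound) to give the enolised acyl derivative.

Step 6
Reactants: 11 5-(1-hydroxyhexylidene)-2,2-dimethyl-1,3-dioxane-4,6-dione; 12 benzenethiol
Product: 13 S-phenyl 3-oxooctanethioate
Conditions: toluene, reflux
Reagents that add atoms: none
Why: Thermal fragmentation of the acyl dioxanedione releases acetone and CO2 and an acylketene, which the thiol should trap as the β-keto thioester (acylketene generation and capture).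

Step 7
Reactants: 8 (2S)-2-acetyl-2,5-dimethylhex-4-enoyl chloride; 13 S-phenyl 3-oxooctanethioate
Product: 15 (4S)-2-hexanoyl-3,5-dihydroxy-4-methyl-4-(3-methylbut-2-en-1-yl)cyclohexa-2,5-dien-1-one, via triacylmethane thioester 14 (not isolated)
Conditions: MgBr2·OEt2 (2.5 equiv), i-Pr2NEt (4 equiv), CH2Cl2, 0 °C, slow addition of 8; rt, then 40 °C; 1 M HCl work-up
Reagents that add atoms: none
Why: The enolate of 13, chelated by MgBr2, is C-acylated by the neopentyl acid chloride 8 to give the MgBr2 chelate of 14; chelation of the C3 and C5 oxygens then lets the amine enolise the methyl ketone, whose only enolisable carbon is the future C6, and this enolate attacks the thioester carbonyl and expels thiophenolate, forming the C1–C6 bond. The closest known reaction types are the soft-enolisation C-acylation of β-dicarbonyl compounds with acid chlorides, the Dieckmann closure of 3,5-dioxo esters to cyclohexane-1,3,5-triones and the magnesium-templated Claisen cyclisation of polyketo esters. Ring A closes in the 6-(enolendo)-exo-trig mode, helped by the gem-disubstituted C4 in the chain. No stereocentre is formed: C4 comes from 8, carries no hydrogen and none of its bonds is broken, so its (S) configuration is carried through. The step needs C- over O-acylation in the first event and, in the second, Claisen attack on the thioester in preference to aldol attack on the hexanoyl carbonyl (1,5 to the methyl ketone) and to O-closure to an enol lactone. The chelate should secure this by tying up the hexanoyl and C3 oxygens as a diketonate, which leaves the twisted thioester as the free electrophile, and aldol or enol-lactone adducts can revert whereas loss of thiophenolate to the doubly enolised trione chelate cannot.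

Step 8
Reactants: 16 benzene-1,3,5-triol (phloroglucinol); 10 hexanoyl chloride
Product: 17 1-(2,4,6-trihydroxyphenyl)hexan-1-one
Conditions: AlCl3 (3.5 equiv), PhNO2/CH2Cl2, 0 to 60 °C; aq HCl work-up
Reagents that add atoms: none
Why: Friedel–Crafts acylation of the threefold-symmetric, highly activated arene can give only one regioisomer, and the new ketone deactivates the ring against a second acylation.

Step 9
Reactants: 17 1-(2,4,6-trihydroxyphenyl)hexan-1-one
Product: 18 1-(2,6-dihydroxy-4-methoxyphenyl)hexan-1-one
Conditions: Me2SO4 (1.0 equiv), K2CO3, acetone, rt to reflux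
Reagents that add atoms: dimethyl sulfate, COS(=O)(=O)OC
Why: The 4-hydroxyl is the only one not hydrogen-bonded to the ketone and the most acidic, so one equivalent of the methylating agent should alkylate it first (regioselective Williamson O-methylation).

Step 10
Reactants: 15 (4S)-2-hexanoyl-3,5-dihydroxy-4-methyl-4-(3-methylbut-2-en-1-yl)cyclohexa-2,5-dien-1-one; 18 1-(2,6-dihydroxy-4-methoxyphenyl)hexan-1-one
Product: 20 CNP0108719.1, (4S)-2-hexanoyl-6-[(3-hexanoyl-2,4-dihydroxy-6-methoxyphenyl)methyl]-3,5-dihydroxy-4-methyl-4-(3-methylbut-2-en-1-yl)cyclohexa-2,5-dien-1-one, via Mannich base 19 (not isolated)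
Conditions: CH2=NMe2+ I−, Et3N, CH2Cl2, 0 °C to rt; then 18 (3 equiv), 1,4-dioxane, 90 °C
Reagents that add atoms: N,N-dimethylmethyleneiminium iodide, C=[N+](C)C.[I-]
Why: Mannich aminomethylation at C6, the only free nucleophilic carbon of 15, followed by thermal loss of dimethylamine should give a 6-methylene trione (quinone-methide-type acceptor) that is captured by C3 of 18, whose two free carbons are equivalent (Mannich reaction, then elimination and Michael addition), with excess 18 suppressing double alkylation and the quaternary centre untouched.

**Compound list**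

1 | tert-butyl 2-methyl-3-oxobutanoate (racemic, configurationally labile) | CC(=O)C(C)C(=O)OC(C)(C)C | starting material
2 | L-valine tert-butyl ester, (S), free base from the commercial hydrochloride | CC(C)[C@H](N)C(=O)OC(C)(C)C | starting material
3 | tert-butyl (2Z)-3-{[(2S)-1-tert-butoxy-3-methyl-1-oxobutan-2-yl]amino}-2-methylbut-2-enoate | C/C(N[C@@H](C(C)C)C(=O)OC(C)(C)C)=C(\C)C(=O)OC(C)(C)C | intermediate
4 | 1-bromo-3-methylbut-2-ene (prenyl bromide) | CC(C)=CCBr | starting material
5 | tert-butyl (2S)-2-[1-({(2S)-1-tert-butoxy-3-methyl-1-oxobutan-2-yl}imino)ethyl]-2,5-dimethylhex-4-enoate (C-alkylated ketimine) | CC(C)(C)OC(=O)[C@@](C)(CC=C(C)C)C(C)=N[C@@H](C(C)C)C(=O)OC(C)(C)C | intermediate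
6 | tert-butyl (2S)-2-acetyl-2,5-dimethylhex-4-enoate | CC(C)(C)OC(=O)[C@@](C)(CC=C(C)C)C(C)=O | intermediate
7 | (2S)-2-acetyl-2,5-dimethylhex-4-enoic acid | OC(=O)[C@@](C)(CC=C(C)C)C(C)=O | intermediate
8 | (2S)-2-acetyl-2,5-dimethylhex-4-enoyl chloride | ClC(=O)[C@@](C)(CC=C(C)C)C(C)=O | intermediate
9 | 2,2-dimethyl-1,3-dioxane-4,6-dione | CC1(C)OC(=O)CC(=O)O1 | starting material
10 | hexanoyl chloride | CCCCCC(Cl)=O | starting material
11 | 5-(1-hydroxyhexylidene)-2,2-dimethyl-1,3-dioxane-4,6-dione | CCCCCC(O)=C1C(=O)OC(C)(C)OC1=O | intermediate
12 | benzenethiol | Sc1ccccc1 | starting material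
13 | S-phenyl 3-oxooctanethioate | CCCCCC(=O)CC(=O)Sc1ccccc1 | intermediate
14 | S-phenyl (4S)-2-hexanoyl-4-methyl-4-(3-methylbut-2-en-1-yl)-3,5-dioxohexanethioate (C2 enolised, configuration there not defined) | CCCCCC(=O)C(C(=O)Sc1ccccc1)C(=O)[C@@](C)(CC=C(C)C)C(C)=O | intermediate
15 | (4S)-2-hexanoyl-3,5-dihydroxy-4-methyl-4-(3-methylbut-2-en-1-yl)cyclohexa-2,5-dien-1-one | CCCCCC(=O)C1=C(O)[C@@](C)(CC=C(C)C)C(O)=CC1=O | intermediate
16 | benzene-1,3,5-triol (phloroglucinol) | Oc1cc(O)cc(O)c1 | starting material
17 | 1-(2,4,6-trihydroxyphenyl)hexan-1-one | CCCCCC(=O)c1c(O)cc(O)cc1O | intermediate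
18 | 1-(2,6-dihydroxy-4-methoxyphenyl)hexan-1-one | CCCCCC(=O)c1c(O)cc(OC)cc1O | intermediate
19 | (4S)-6-[(dimethylamino)methyl]-2-hexanoyl-3,5-dihydroxy-4-methyl-4-(3-methylbut-2-en-1-yl)cyclohexa-2,5-dien-1-one (Mannich base) | CCCCCC(=O)C1=C(O)[C@@](C)(CC=C(C)C)C(O)=C(CN(C)C)C1=O | intermediate
20 | CNP0108719.1, (4S)-2-hexanoyl-6-[(3-hexanoyl-2,4-dihydroxy-6-methoxyphenyl)methyl]-3,5-dihydroxy-4-methyl-4-(3-methylbut-2-en-1-yl)cyclohexa-2,5-dien-1-one | CCCCCC(=O)C1=C(O)[C@@](C)(CC=C(C)C)C(O)=C(Cc2c(OC)cc(O)c(C(=O)CCCCC)c2O)C1=O | target

**Step count and risks**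

Total step count: 10. Longest linear sequence: 6 steps (steps 1, 2, 3, 4, 7, 10).

Step 7. The methyl-ketone enolate may add to the hexanoyl carbonyl (aldol diversion), or the thioester may be consumed before the ring closes. The fallback sets out from 8, separates the two events and gives up the thioester. Acid chloride 8 acylates commercially available methyl 3-oxooctanoate (MgCl2, pyridine, CH2Cl2) to give the isolable methyl (4S)-2-hexanoyl-4-methyl-4-(3-methylbut-2-en-1-yl)-3,5-dioxohexanoate F1. F1 is then closed in a separate operation with Mg(OMe)2 in MeOH at reflux (magnesium-templated Dieckmann cyclisation of a polyketo ester), and the route is rejoined at 15.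

Step 10. The methylene bridge may exchange reversibly (retro-Michael and re-addition), scrambling the partners into symmetrical dimers, and the remaining free carbon of ring B may be alkylated a second time. The fallback sets out from 18: formylation (POCl3, DMF, then aqueous hydrolysis; Vilsmeier–Haack) gives 3-hexanoyl-2,4-dihydroxy-6-methoxybenzaldehyde F2. Trione 15 and F2 are then joined by reductive alkylation (catalytic L-proline, diethyl 2,6-dimethyl-1,4-dihydropyridine-3,5-dicarboxylate, CH2Cl2, rt). This is a Knoevenagel condensation followed by conjugate hydride transfer to the alkylidene trione, which fixes the bridge irreversibly; the route is rejoined at 20.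

Step 2. The alkylation of the acyclic aza-enolate may show poor facial selectivity. The fallback sets out from 1 and 4: alkylation with K2CO3 in acetone gives racemic tert-butyl 2-acetyl-2,5-dimethylhex-4-enoate F3. F3 is resolved by preparative chromatography on a chiral stationary phase into 6 and its enantiomer tert-butyl (2R)-2-acetyl-2,5-dimethylhex-4-enoate F4, which is set aside; the route is rejoined at 6.

Further compounds
F1 | step 7 | methyl (4S)-2-hexanoyl-4-methyl-4-(3-methylbut-2-en-1-yl)-3,5-dioxohexanoate | CCCCCC(=O)C(C(=O)OC)C(=O)[C@@](C)(CC=C(C)C)C(C)=O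
F2 | step 10 | 3-hexanoyl-2,4-dihydroxy-6-methoxybenzaldehyde | CCCCCC(=O)c1c(O)cc(OC)c(C=O)c1O
F3 | step 2 | racemic tert-butyl 2-acetyl-2,5-dimethylhex-4-enoate | CC(C)(C)OC(=O)C(C)(CC=C(C)C)C(C)=O
F4 | step 2 | tert-butyl (2R)-2-acetyl-2,5-dimethylhex-4-enoate | CC(C)(C)OC(=O)[C@](C)(CC=C(C)C)C(C)=O
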